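**Retrosynthetic overview**
- The plan rests on ring A of the chromanone, which carries oxygen on three neighbouring carbons: C7 (OMe), C8 (OMe) and C8a (O1 of ring C). A C7-OH/C8-OMe guaiacol with the acyl chain on C4a can be oxidised to its 8,8-dimethoxy dienone, and C8a of that dienone is the acceptor for the C2 hydroxyl.
- Key disconnection: the O1–C8a bond of ring C, made by oxidative dearomatisation of the ring A phenol, oxa-conjugate addition of the C2 hydroxyl and loss of methanol to rearomatise.
- The cyclisation precursor, a (3S)-β-hydroxy ketone, comes from a catalytic asymmetric Mukaiyama aldol (C2–C3 bond, the only stereocentre) between the bis-silyl enol ether of acetovanillone and O-benzylated 3-hydroxy-4,5-dimethoxybenzaldehyde.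
- End game: base-free O-methylation at C7, then removal of the ring B benzyl group.
- Ring order: rings A and B are bought as arenes; ring C is the only ring formed, in the key step.

Key step: step 4

Remark on the chemistry: the aldol catalyst is the bisphosphoramide CH2[CH2CH2N(Me)P(O)(NMe)2C20H12]2 (C20H12 = 1,1'-binaphthalene-2,2'-diyl; SMILES without axial descriptors CN(CCCCCN(C)P1(=O)N(C)c2ccc3ccccc3c2-c2c(N1C)ccc1ccccc21)P1(=O)N(C)c2ccc3ccccc3c2-c2c(N1C)ccc1ccccc21). Its (S,S)-antipode is assumed to direct the enol ether to the Si face of the aldehyde; the configuration of the aldol product is to be checked by MTPA ester analysis, and the (R,R)-antipode is used instead if the sense is the opposite.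

Step 1
Reactants: 1 3-hydroxy-4,5-dimethoxybenzaldehyde; 2 benzyl bromide
Product: 3 3-(benzyloxy)-4,5-dimethoxybenzaldehyde
Conditions: K2CO3, DMF, rt to 50 °C
Reagents that add atoms: benzyl bromide (compound 2), BrCc1ccccc1
Why: Williamson ether synthesis on the only phenol; the aldehyde has no enolisable hydrogen and is inert to carbonate, and the benzyl ether keeps the ring B guaiacol-type phenol from being oxidised later.

Step 2
Reactants: 4 acetovanillone
Product: 5 1-[3-methoxy-4-(trimethylsilyloxy)phenyl]-1-(trimethylsilyloxy)ethene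
Conditions: Me3SiOTf (2.3 equiv), Et3N (3 equiv), CH2Cl2, 0 °C; pentane extraction without water, Kugelrohr distillation
Reagents that add atoms: trimethylsilyl trifluoromethanesulfonate, C[Si](C)(C)OS(=O)(=O)C(F)(F)F
Why: Soft enolisation and O-silylation of an aryl methyl ketone with a silyl triflate and a tertiary amine, which silylates the phenol in the same flask, so the aryl silyl ether serves as a protecting group that costs no step of its own.

Step 3
Reactants: 3 3-(benzyloxy)-4,5-dimethoxybenzaldehyde; 5 1-[3-methoxy-4-(trimethylsilyloxy)phenyl]-1-(trimethylsilyloxy)ethene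
Product: 7 (3S)-3-[3-(benzyloxy)-4,5-dimethoxyphenyl]-3-hydroxy-1-(4-hydroxy-3-methoxyphenyl)propan-1-one, via trichlorosilyl aldolate 6 (not isolated)
Conditions: SiCl4 (1.5 equiv), (S,S)-CH2[CH2CH2N(Me)P(O)(NMe)2C20H12]2 (5 mol%), iPr2NEt (10 mol%), CH2Cl2, −78 °C; then sat. aq. NaHCO3, MeOH, 0 °C to rt
Reagents that add atoms: none
Why: Lewis-base-catalysed Mukaiyama aldol addition, a known reaction of methyl ketone silyl enol ethers with aromatic aldehydes, in which the chiral bisphosphoramide binds SiCl4 to a chiral trichlorosilyl cation that activates the aldehyde, the enol ether adds through an open transition state to the Si face and so sets C3 as S, chloride takes up the enol silyl group, and the bicarbonate work-up hydrolyses both the O–SiCl3 bond and the labile aryl O–SiMe3 bond.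

Step 4
Reactants: 7 (3S)-3-[3-(benzyloxy)-4,5-dimethoxyphenyl]-3-hydroxy-1-(4-hydroxy-3-methoxyphenyl)propan-1-one
Product: 10 (2S)-2-[3-(benzyloxy)-4,5-dimethoxyphenyl]-7-hydroxy-8-methoxychroman-4-one, via dimethoxy dienone 8 (not isolated), via dienol ketal adduct 9 (not isolated)
Conditions: PhI(OAc)2 (1.0 equiv, one portion), MeOH (0.01 M), −20 °C, 20 min; then rt
Reagents that add atoms: methanol, CO (solvent; C8 of 8 holds one methoxy group from it and either methoxy group can leave from 9, so the C8 OCH3 of 10 may be solvent-derived; there is no net gain of atoms)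
Why: Proposed new method: PhI(OAc)2 oxidises the C7 phenol of the 4-acylguaiacol 7 through its aryloxy trivalent-iodine ester, methanol is taken up at C8 to give the 8,8-dimethoxy dienone 8, the C2 hydroxyl then adds to C8a (at once the β-carbon of the C4 enone and the δ-carbon of the C7 dienone) to give 9, and acetic-acid-assisted loss of methanol from C8 returns the arene with O1 on C8a and a free C7 phenol. The closest known reaction type is the generation of masked o-benzoquinones from 2-methoxyphenols with PhI(OAc)2 in methanol together with the addition of nitrogen and carbon nucleophiles to o-quinone monoketals followed by rearomatisation; ring closure by a hydroxyl group to a chromanone has not been shown. Ring C closes in a 6-endo-trig oxa-conjugate addition, both carbons of the attacked C4a=C8a bond lying in the new ring. No lasting stereocentre is formed (C8a of 9 is sp3 only until methanol leaves), and C2 should keep its S configuration because its C–O bond is never broken and the weakly acidic medium should not open the β-aryloxy ketone. The step needs site selectivity between C8a and C5, both of which would give a six-membered ring: only the adduct at C8a can expel methanol and aromatise, so the reversible adduct at C5 should drain into 10, and C8a is in addition the doubly activated carbon. It also needs chemoselectivity, which rests on the benzyl ether that keeps ring B from being oxidised, on adding one equivalent of oxidant in one portion in the cold so that it is consumed before the more electron-rich phenol 10 appears, and on high dilution, which holds back Diels–Alder dimerisation of 8.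

Step 5
Reactants: 10 (2S)-2-[3-(benzyloxy)-4,5-dimethoxyphenyl]-7-hydroxy-8-methoxychroman-4-one
Product: 11 (2S)-2-[3-(benzyloxy)-4,5-dimethoxyphenyl]-7,8-dimethoxychroman-4-one
Conditions: Me3SiCHN2 (2 M in hexanes, 3 equiv), MeOH/toluene 1:3, 0 °C to rt
Reagents that add atoms: (trimethylsilyl)diazomethane, C[Si](C)(C)C=[N+]=[N-]
Why: O-methylation of a phenol with (trimethylsilyl)diazomethane in methanol, in which the C7 phenol (vinylogous to the C4 carbonyl and therefore acidic) protonates the reagent, methanol removes silicon and the methyldiazonium ion alkylates the phenoxide, all without added base, so the chromanone is not opened to the chalcone and C2 is not racemised.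

Step 6
Reactants: 11 (2S)-2-[3-(benzyloxy)-4,5-dimethoxyphenyl]-7,8-dimethoxychroman-4-one
Product: 12 (2S)-2-(3-hydroxy-4,5-dimethoxyphenyl)-7,8-dimethoxychroman-4-one
Conditions: H2 (1 atm), 10% Pd/C, EtOAc, rt, stopped after one equivalent of H2
Reagents that add atoms: none
Why: Catalytic hydrogenolysis of a benzyl aryl ether, in which the unhindered primary benzyl–O bond should be cleaved before the secondary C2–O1 bond and the conjugated C4 ketone under one atmosphere in a neutral solvent.

**Compound list**
1 | 3-hydroxy-4,5-dimethoxybenzaldehyde | COc1cc(C=O)cc(O)c1OC | starting material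
2 | benzyl bromide | BrCc1ccccc1 | starting material
3 | 3-(benzyloxy)-4,5-dimethoxybenzaldehyde | COc1cc(C=O)cc(OCc2ccccc2)c1OC | intermediate
4 | acetovanillone, 1-(4-hydroxy-3-methoxyphenyl)ethanone | CC(=O)c1ccc(O)c(OC)c1 | starting material
5 | 1-[3-methoxy-4-(trimethylsilyloxy)phenyl]-1-(trimethylsilyloxy)ethene | C=C(O[Si](C)(C)C)c1ccc(O[Si](C)(C)C)c(OC)c1 | intermediate
6 | (1S)-1-[3-(benzyloxy)-4,5-dimethoxyphenyl]-3-[3-methoxy-4-(trimethylsilyloxy)phenyl]-3-oxopropyl trichlorosilyl ether | COc1cc([C@@H](O[Si](Cl)(Cl)Cl)CC(=O)c2ccc(O[Si](C)(C)C)c(OC)c2)cc(OCc3ccccc3)c1OC | intermediate (not isolated)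
7 | (3S)-3-[3-(benzyloxy)-4,5-dimethoxyphenyl]-3-hydroxy-1-(4-hydroxy-3-methoxyphenyl)propan-1-one | COc1cc([C@@H](O)CC(=O)c2ccc(O)c(OC)c2)cc(OCc3ccccc3)c1OC | intermediate
8 | 4-{(3S)-3-[3-(benzyloxy)-4,5-dimethoxyphenyl]-3-hydroxypropanoyl}-6,6-dimethoxycyclohexa-2,4-dien-1-one | COc1cc([C@@H](O)CC(=O)C2=CC(OC)(OC)C(=O)C=C2)cc(OCc3ccccc3)c1OC | intermediate (not isolated)
9 | (2S)-2-[3-(benzyloxy)-4,5-dimethoxyphenyl]-7-hydroxy-8,8-dimethoxy-2,3,8,8a-tetrahydro-4H-chromen-4-one, configuration at C8a undefined | COc1cc([C@@H]2CC(=O)C3=CC=C(O)C(OC)(OC)C3O2)cc(OCc4ccccc4)c1OC | intermediate (not isolated)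
10 | (2S)-2-[3-(benzyloxy)-4,5-dimethoxyphenyl]-7-hydroxy-8-methoxychroman-4-one | COc1cc([C@@H]2CC(=O)c3ccc(O)c(OC)c3O2)cc(OCc4ccccc4)c1OC | intermediate
11 | (2S)-2-[3-(benzyloxy)-4,5-dimethoxyphenyl]-7,8-dimethoxychroman-4-one | COc1cc([C@@H]2CC(=O)c3ccc(OC)c(OC)c3O2)cc(OCc4ccccc4)c1OC | intermediate
12 | (2S)-2-(3-hydroxy-4,5-dimethoxyphenyl)-7,8-dimethoxychroman-4-one | COc1cc([C@@H]2CC(=O)c3ccc(OC)c(OC)c3O2)cc(O)c1OC | target

Total step count: 6
Longest linear sequence: 5 steps (steps 2, 3, 4, 5 and 6 from acetovanillone; the branch through step 1 is equally long)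

**Steps most likely to fail**

Step 4 (proposed new method). The dienone may dimerise by Diels–Alder reaction faster than the hydroxyl adds, the hydroxyl may not add at all so that the dienone lingers and decomposes, the β-hydroxy ketone may lose water, or the freed phenol may be oxidised a second time. The fallback uses known chemistry and forms the O1–C2 bond instead of the O1–C8a bond, by Mitsunobu ring closure of a 2'-hydroxy aldol with inversion. It sets out from 3 and comes back to the route at 11, so steps 4 and 5 fall away. Commercial 1-(2-hydroxy-3,4-dimethoxyphenyl)ethanone F1 is bis-silylated as in step 2 (Me3SiOTf, Et3N) to 1-[3,4-dimethoxy-2-(trimethylsilyloxy)phenyl]-1-(trimethylsilyloxy)ethene F2. Addition of F2 to 3 under the conditions of step 3, but with the mirror-image (R,R)-catalyst, should give through the trichlorosilyl aldolate F3 and bicarbonate work-up (3R)-3-[3-(benzyloxy)-4,5-dimethoxyphenyl]-3-hydroxy-1-(2-hydroxy-3,4-dimethoxyphenyl)propan-1-one F4. PPh3 and diisopropyl azodicarboxylate in THF at 0 °C then activate the secondary alcohol, and the ortho phenol displaces it with inversion to give the (2S)-chromanone 11.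

Step 3. Facial selectivity may be poor with this electron-rich, trioxygenated aldehyde, or the silyl groups of 5 may be lost early, so that liberated HCl drives an unselective background addition. The fallback sets the stereocentre by catalytic asymmetric conjugate borylation of a chalcone; it sets out from 4 and 3 and comes back at 7. Claisen–Schmidt condensation (KOH, EtOH/H2O, rt) should give (2E)-3-[3-(benzyloxy)-4,5-dimethoxyphenyl]-1-(4-hydroxy-3-methoxyphenyl)prop-2-en-1-one F5. Silylation (tBuMe2SiCl, imidazole, DMF) gives (2E)-3-[3-(benzyloxy)-4,5-dimethoxyphenyl]-1-[4-(tert-butyldimethylsilyloxy)-3-methoxyphenyl]prop-2-en-1-one F6. Conjugate borylation with bis(pinacolato)diboron, CuCl, NaOtBu, MeOH and the ligand 1-[2-(diphenylphosphino)ferrocenyl]ethyldicyclohexylphosphine (the antipode that gives the 3S product) in THF gives (3S)-3-[3-(benzyloxy)-4,5-dimethoxyphenyl]-1-[4-(tert-butyldimethylsilyloxy)-3-methoxyphenyl]-3-(4,4,5,5-tetramethyl-1,3,2-dioxaborolan-2-yl)propan-1-one F7. Oxidation with NaBO3·4H2O in THF/H2O, with retention at carbon, gives (3S)-3-[3-(benzyloxy)-4,5-dimethoxyphenyl]-1-[4-(tert-butyldimethylsilyloxy)-3-methoxyphenyl]-3-hydroxypropan-1-one F8. Bu4NF buffered with AcOH in THF at 0 °C then frees the phenol to give 7.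

Step 6. Over-reduction is the risk: hydrogenolysis of the benzylic C2–O1 bond, which would open ring C, or reduction of the C4 ketone. The fallback sets out from 11 and comes back at 12 without any new compound on the way (F0). It replaces the reductive cleavage by Lewis-acid debenzylation with BCl3 and pentamethylbenzene in CH2Cl2 at −78 °C, where the benzyl cation is taken up by the arene and no hydrogen or metal surface is present.

**Further compounds**
F1 | step 4 | 1-(2-hydroxy-3,4-dimethoxyphenyl)ethanone (purchased) | CC(=O)c1ccc(OC)c(OC)c1O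
F2 | step 4 | 1-[3,4-dimethoxy-2-(trimethylsilyloxy)phenyl]-1-(trimethylsilyloxy)ethene | C=C(O[Si](C)(C)C)c1ccc(OC)c(OC)c1O[Si](C)(C)C
F3 | step 4 | (1R)-1-[3-(benzyloxy)-4,5-dimethoxyphenyl]-3-[3,4-dimethoxy-2-(trimethylsilyloxy)phenyl]-3-oxopropyl trichlorosilyl ether (not isolated) | COc1cc([C@H](O[Si](Cl)(Cl)Cl)CC(=O)c2ccc(OC)c(OC)c2O[Si](C)(C)C)cc(OCc3ccccc3)c1OC
F4 | step 4 | (3R)-3-[3-(benzyloxy)-4,5-dimethoxyphenyl]-3-hydroxy-1-(2-hydroxy-3,4-dimethoxyphenyl)propan-1-one | COc1cc([C@H](O)CC(=O)c2ccc(OC)c(OC)c2O)cc(OCc3ccccc3)c1OC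
F5 | step 3 | (2E)-3-[3-(benzyloxy)-4,5-dimethoxyphenyl]-1-(4-hydroxy-3-methoxyphenyl)prop-2-en-1-one | COc1cc(/C=C/C(=O)c2ccc(O)c(OC)c2)cc(OCc3ccccc3)c1OC
F6 | step 3 | (2E)-3-[3-(benzyloxy)-4,5-dimethoxyphenyl]-1-[4-(tert-butyldimethylsilyloxy)-3-methoxyphenyl]prop-2-en-1-one | COc1cc(/C=C/C(=O)c2ccc(O[Si](C)(C)C(C)(C)C)c(OC)c2)cc(OCc3ccccc3)c1OC
F7 | step 3 | (3S)-3-[3-(benzyloxy)-4,5-dimethoxyphenyl]-1-[4-(tert-butyldimethylsilyloxy)-3-methoxyphenyl]-3-(4,4,5,5-tetramethyl-1,3,2-dioxaborolan-2-yl)propan-1-one | COc1cc([C@@H](B2OC(C)(C)C(C)(C)O2)CC(=O)c3ccc(O[Si](C)(C)C(C)(C)C)c(OC)c3)cc(OCc4ccccc4)c1OC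
F8 | step 3 | (3S)-3-[3-(benzyloxy)-4,5-dimethoxyphenyl]-1-[4-(tert-butyldimethylsilyloxy)-3-methoxyphenyl]-3-hydroxypropan-1-one | COc1cc([C@@H](O)CC(=O)c2ccc(O[Si](C)(C)C(C)(C)C)c(OC)c2)cc(OCc3ccccc3)c1OC
F0 | step 6 | none | none
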